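**Strategy.** Everything rests on letting a carboxyl group stand in for C1, the methylidene-bearing carbon of ring A. In ring B, C9(Me)Cl lies 1,4 and C8HBr 1,3 to the spiro carbon C6, with Cl on the face of C1 and Br on the face of C5 (CMe2). NBS bromolactonisation of (1R)-4-methyl-1-(2-methylbut-3-yn-2-yl)cyclohex-3-ene-1-carboxylic acid therefore closes a bridged δ-lactone that places oxygen on C9 from the C1 face and bromine on C8 anti to it in one operation. Oxygen is then exchanged for chloride with retention, and the lactone carbon and the alkyne are grown into ring A (aldol closure, vinyl bromide, reagent-controlled carbonyl reduction).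

Key step: step 11

Remark (atom labels): target numbering is used for the corresponding atoms of all intermediates: ring A C1(=CH2)–C2(OH)–C3=C4(Br)–C5(Me2)–C6; ring B C6–C7H2–C8HBr–C9(Me)Cl–C10H2–C11H2.

Remark (assumption): the enantiomer of the lithium amide in step 8 and of the oxazaborolidine in step 21 is chosen from the usual empirical models; the mirror-image reagent is equally available if the sense proves opposite.

Step 1
Reactants: 1 1,4-dioxaspiro[4.5]decane-8-carboxylic acid; 2 1-bromo-3-methylbut-2-ene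
Product: 3 3-methylbut-2-en-1-yl 1,4-dioxaspiro[4.5]decane-8-carboxylate
Conditions: K2CO3, DMF, rt
Reagents that add atoms: 1-bromo-3-methylbut-2-ene, CC(C)=CCBr
Why: SN2 O-alkylation of the potassium carboxylate by an allylic bromide is fast and forms no stereocentre.

Step 2
Reactants: 3 3-methylbut-2-en-1-yl 1,4-dioxaspiro[4.5]decane-8-carboxylate
Product: 6 8-(2-methylbut-3-en-2-yl)-1,4-dioxaspiro[4.5]decane-8-carboxylic acid, via silyl ketene acetal 4 (not isolated), via trimethylsilyl ester 5 (not isolated)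
Conditions: LDA, THF, −78 °C; Me3SiCl, −78 → 60 °C; then H2O
Reagents that add atoms: none
Why: Ireland–Claisen rearrangement of the ketene acetal of the symmetrical ester joins the ring carbon to the dimethyl-substituted allyl terminus through a six-membered transition state, the standard way to make two adjacent quaternary carbons, and no stereocentre arises because the ring is still symmetrical.

Step 3
Reactants: 6 8-(2-methylbut-3-en-2-yl)-1,4-dioxaspiro[4.5]decane-8-carboxylic acid; 7 2-(trimethylsilyl)ethanol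
Product: 8 2-(trimethylsilyl)ethyl 8-(2-methylbut-3-en-2-yl)-1,4-dioxaspiro[4.5]decane-8-carboxylate
Conditions: PPh3, DIAD, THF, 0 °C → rt
Reagents that add atoms: 2-(trimethylsilyl)ethanol, C[Si](C)(C)CCO
Why: Mitsunobu esterification uses the hindered carboxylate as nucleophile at the primary carbon of the activated alcohol and gives an ester that fluoride can later remove without attack at the crowded carbonyl.

Step 4
Reactants: 8 2-(trimethylsilyl)ethyl 8-(2-methylbut-3-en-2-yl)-1,4-dioxaspiro[4.5]decane-8-carboxylate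
Product: 10 2-(trimethylsilyl)ethyl 8-(2-methyl-1-oxopropan-2-yl)-1,4-dioxaspiro[4.5]decane-8-carboxylate, via ozonide 9 (not isolated)
Conditions: O3, CH2Cl2, −78 °C; then PPh3, −78 °C → rt
Reagents that add atoms: ozone, O=[O+][O-]
Why: Ozonolysis with reductive work-up cleaves the only alkene to the non-enolisable aldehyde, while ketal and ester are inert to ozone.

Step 5
Reactants: 10 2-(trimethylsilyl)ethyl 8-(2-methyl-1-oxopropan-2-yl)-1,4-dioxaspiro[4.5]decane-8-carboxylate; 11 dimethyl (1-diazo-2-oxopropyl)phosphonate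
Product: 12 2-(trimethylsilyl)ethyl 8-(2-methylbut-3-yn-2-yl)-1,4-dioxaspiro[4.5]decane-8-carboxylate
Conditions: K2CO3, MeOH, 0 °C → rt
Reagents that add atoms: dimethyl (1-diazo-2-oxopropyl)phosphonate, COP(=O)(OC)C(=[N+]=[N-])C(C)=O
Why: Seyferth–Gilbert homologation in its Ohira–Bestmann form turns a non-enolisable aldehyde into the terminal alkyne under carbonate conditions that leave the ketal and the hindered ester untouched.

Step 6
Reactants: 12 2-(trimethylsilyl)ethyl 8-(2-methylbut-3-yn-2-yl)-1,4-dioxaspiro[4.5]decane-8-carboxylate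
Product: 14 2-(trimethylsilyl)ethyl 8-[2-methyl-4-(trimethylsilyl)but-3-yn-2-yl]-1,4-dioxaspiro[4.5]decane-8-carboxylate, via lithium acetylide 13 (not isolated)
Conditions: LDA, THF, −78 °C; then Me3SiCl, −78 °C → rt
Reagents that add atoms: chlorotrimethylsilane, C[Si](C)(C)Cl
Why: Deprotonation of the alkyne (the only acidic C–H, since the ester has no α-hydrogen) and C-silylation of the acetylide mask that C–H before the lithium amide step.

Step 7
Reactants: 14 2-(trimethylsilyl)ethyl 8-[2-methyl-4-(trimethylsilyl)but-3-yn-2-yl]-1,4-dioxaspiro[4.5]decane-8-carboxylate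
Product: 15 2-(trimethylsilyl)ethyl 1-[2-methyl-4-(trimethylsilyl)but-3-yn-2-yl]-4-oxocyclohexane-1-carboxylate
Conditions: 1 M HCl (cat.), THF–H2O, rt
Reagents that add atoms: water, O
Why: Acid-catalysed ketal hydrolysis is tolerated by the alkynylsilane and the silylethyl ester and gives an achiral ketone with a mirror plane through C1 and C4 of the cyclohexanone.

Step 8
Reactants: 15 2-(trimethylsilyl)ethyl 1-[2-methyl-4-(trimethylsilyl)but-3-yn-2-yl]-4-oxocyclohexane-1-carboxylate
Product: 17 2-(trimethylsilyl)ethyl (1R)-1-[2-methyl-4-(trimethylsilyl)but-3-yn-2-yl]-4-(trifluoromethanesulfonyloxy)cyclohex-3-ene-1-carboxylate, via lithium enolate 16 (not isolated)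
Conditions: (R,R)-bis(1-phenylethyl)amine·HCl, n-BuLi (2 equiv), THF, −78 °C; 15; then PhNTf2, −78 → 0 °C
Reagents that add atoms: N-phenylbis(trifluoromethanesulfonimide), O=S(=O)(N(c1ccccc1)S(=O)(=O)C(F)(F)F)C(F)(F)F
Why: Enantioselective deprotonation of a prochiral 4,4-disubstituted cyclohexanone by a homochiral lithium amide in the presence of LiCl, with the tertiary alkyl group equatorial so that one of the two enantiotopic axial α-hydrogens is removed, followed by O-triflation of the enolate, should set the quaternary centre as R (sense by analogy with 4-tert-butylcyclohexanone).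

Step 9
Reactants: 17 2-(trimethylsilyl)ethyl (1R)-1-[2-methyl-4-(trimethylsilyl)but-3-yn-2-yl]-4-(trifluoromethanesulfonyloxy)cyclohex-3-ene-1-carboxylate
Product: 18 2-(trimethylsilyl)ethyl (1R)-4-methyl-1-[2-methyl-4-(trimethylsilyl)but-3-yn-2-yl]cyclohex-3-ene-1-carboxylate
Conditions: MeMgBr, Fe(acac)3 (5 mol %), THF–NMP, −30 → 0 °C
Reagents that add atoms: methylmagnesium bromide, C[Mg]Br
Why: Iron-catalysed Kumada-type cross-coupling of an alkenyl triflate with a methyl Grignard reagent runs below 0 °C, faster than attack on the hindered ester, and does not touch the stereocentre.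

Step 10
Reactants: 18 2-(trimethylsilyl)ethyl (1R)-4-methyl-1-[2-methyl-4-(trimethylsilyl)but-3-yn-2-yl]cyclohex-3-ene-1-carboxylate
Product: 19 (1R)-4-methyl-1-(2-methylbut-3-yn-2-yl)cyclohex-3-ene-1-carboxylic acid
Conditions: Bu4NF, THF, rt → 40 °C; then dilute HCl work-up
Reagents that add atoms: none
Why: Fluoride removes the alkynyl silyl group and fragments the 2-(trimethylsilyl)ethyl ester by β-elimination of ethene without attack at the hindered carbonyl, and the free acid can be crystallised (if needed as an amine salt) to raise its enantiomeric purity before the key step.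

Step 11
Reactants: 19 (1R)-4-methyl-1-(2-methylbut-3-yn-2-yl)cyclohex-3-ene-1-carboxylic acid; 20 N-bromosuccinimide
Product: 22 (1S,4R,6S)-6-bromo-1-methyl-4-(2-methylbut-3-yn-2-yl)-2-oxabicyclo[2.2.2]octan-3-one, via bromonium carboxylate 21 (not isolated)
Conditions: NBS (1.05 equiv), NaHCO3, CH2Cl2, −20 → 0 °C, dark
Reagents that add atoms: N-bromosuccinimide, O=C1CCC(=O)N1Br
Why: NBS transfers Br+ reversibly to either face of the trisubstituted alkene, but only the bromonium ion on the face away from the axial carboxylate can be trapped, and the carboxylate oxygen opens it at the methyl-bearing carbon. The closest known reaction type is bromo- and iodolactonisation of cyclohex-3-ene-1-carboxylic acids to bridged bicyclic lactones. The 2-oxabicyclo[2.2.2]octanone ring closes by attack of oxygen across the six-membered ring (1,4) through a boat, a 6-exo opening when counted along the CH2–CH2 bridge. C9 (C–O on the carboxyl face) is fixed by the tether and C8 (C–Br on the opposite face) by the anti opening of the bromonium ion, the absolute sense coming from the quaternary centre set in step 8. The step needs oxygen at the tertiary carbon (not 1,3-closure to the γ-lactone) and reaction at the alkene rather than the alkyne. The polarised bromonium ion with its long bond to the tertiary carbon, buffered low-temperature conditions, the equatorial preference of the tertiary alkyl arm that holds the carboxylate axial, and the low reactivity of an unactivated terminal alkyne toward Br+ without silver should secure both.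

Step 12
Reactants: 22 (1S,4R,6S)-6-bromo-1-methyl-4-(2-methylbut-3-yn-2-yl)-2-oxabicyclo[2.2.2]octan-3-one
Product: 24 (1R,3S,4S)-3-bromo-4-chloro-4-methyl-1-(2-methylbut-3-yn-2-yl)cyclohexane-1-carbonyl chloride, via chloro acid 23 (not isolated)
Conditions: HCl (4 M in 1,4-dioxane), CH2Cl2, 0 °C → rt; then (COCl)2, cat. DMF, rt
Reagents that add atoms: hydrogen chloride, Cl; oxalyl chloride, O=C(Cl)C(=O)Cl
Why: Acidolysis of a tertiary alkyl–oxygen bond (as in cleavage of tert-alkyl esters by HCl) with neighbouring-group participation: bromine on C8 assists ionisation at C9 (the reverse of step 11) and chloride opens the bromonium ion at the tertiary carbon on the face that oxygen leaves, so C9 should keep its configuration by double inversion, while conversion of the freed carboxyl into the acid chloride stops re-lactonisation.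

Step 13
Reactants: 24 (1R,3S,4S)-3-bromo-4-chloro-4-methyl-1-(2-methylbut-3-yn-2-yl)cyclohexane-1-carbonyl chloride; 25 (trimethylsilyl)methylmagnesium chloride
Product: 27 {2-[(1R,3S,4S)-3-bromo-4-chloro-4-methyl-1-(2-methylbut-3-yn-2-yl)cyclohexyl]prop-2-en-1-yl}trimethylsilane, via bis(silylmethyl) carbinol 26 (not isolated)
Conditions: Me3SiCH2MgCl, CeCl3, THF, −78 → 0 °C; then SiO2, CH2Cl2, rt
Reagents that add atoms: (trimethylsilyl)methylmagnesium chloride, C[Si](C)(C)C[Mg]Cl
Why: Double addition of the non-basic organocerium reagent to the hindered acid chloride and Peterson olefination of the β-hydroxysilane on silica install the methylidene carbon and the future C2 in one operation, the alkyne C–H and both alkyl halides being inert to organocerium reagents at low temperature.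

Step 14
Reactants: 27 {2-[(1R,3S,4S)-3-bromo-4-chloro-4-methyl-1-(2-methylbut-3-yn-2-yl)cyclohexyl]prop-2-en-1-yl}trimethylsilane
Product: 29 2-[(1R,3S,4S)-3-bromo-4-chloro-4-methyl-1-(2-methylbut-3-yn-2-yl)cyclohexyl]prop-2-en-1-ol, via epoxysilane 28 (not isolated)
Conditions: dimethyldioxirane, acetone, 0 °C; then Bu4NF, THF, 0 °C → rt
Reagents that add atoms: dimethyldioxirane, CC1(C)OO1
Why: Epoxidation of the electron-rich 1,1-disubstituted alkene (the alkyne is inert) and fluoride-induced Peterson-type opening of the β-silyl epoxide give the 2-substituted allylic alcohol, the transient epoxide stereocentre being destroyed in the elimination.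

Step 15
Reactants: 29 2-[(1R,3S,4S)-3-bromo-4-chloro-4-methyl-1-(2-methylbut-3-yn-2-yl)cyclohexyl]prop-2-en-1-ol
Product: 30 2-[(1R,3S,4S)-3-bromo-4-chloro-4-methyl-1-(2-methylbut-3-yn-2-yl)cyclohexyl]prop-2-enal
Conditions: Dess–Martin periodinane, CH2Cl2, 0 °C → rt
Reagents that add atoms: none
Why: Dess–Martin oxidation of the primary allylic alcohol gives the non-enolisable 2-substituted acrolein without touching the tertiary chloride or the secondary bromide.

Step 16
Reactants: 30 2-[(1R,3S,4S)-3-bromo-4-chloro-4-methyl-1-(2-methylbut-3-yn-2-yl)cyclohexyl]prop-2-enal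
Product: 31 2-[(1S,3S,4S)-3-bromo-4-chloro-4-methyl-1-(2-methyl-3-oxobutan-2-yl)cyclohexyl]prop-2-enal
Conditions: Ph3PAuNTf2 (3 mol %), H2O (5 equiv), 1,4-dioxane, 40 °C
Reagents that add atoms: water, O
Why: Gold-catalysed Markovnikov hydration puts oxygen on the internal alkyne carbon to give the methyl ketone, the electron-poor enal double bond being too unreactive to add to the activated alkyne (the descriptor at the quaternary carbon changes only because the priorities change).

Step 17
Reactants: 31 2-[(1S,3S,4S)-3-bromo-4-chloro-4-methyl-1-(2-methyl-3-oxobutan-2-yl)cyclohexyl]prop-2-enal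
Product: 33 8-bromo-9-chloro-5,5,9-trimethyl-1-methylidene-2-(triethylsilyloxy)spiro[5.5]undecan-4-one (target numbering; C6 C8 C9 as in 39; both C2 epimers), via lithium aldolate 32 (not isolated)
Conditions: LiHMDS, THF, −78 °C; then Et3SiOTf, −78 °C
Reagents that add atoms: triethylsilyl trifluoromethanesulfonate, CC[Si](CC)(CC)OS(=O)(=O)C(F)(F)F
Why: Intramolecular aldol addition (6-exo-trig closure by the enolate carbon): the kinetic enolate of the methyl ketone, the only enolisable position, adds 1,2 to the aldehyde to close ring A and the aldolate is silylated cold to prevent retro-aldol reaction and dehydration, C2 being left uncontrolled here and corrected in steps 20 and 21.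

Step 18
Reactants: 33 8-bromo-9-chloro-5,5,9-trimethyl-1-methylidene-2-(triethylsilyloxy)spiro[5.5]undecan-4-one
Product: 35 8-bromo-9-chloro-5,5,9-trimethyl-1-methylidene-2-(triethylsilyloxy)spiro[5.5]undec-3-en-4-yl trifluoromethanesulfonate (target numbering; C6 C8 C9 as in 39; both C2 epimers), via potassium enolate 34 (not isolated)
Conditions: KHMDS, THF, −78 °C; then PhNTf2, −78 → −40 °C
Reagents that add atoms: N-phenylbis(trifluoromethanesulfonimide), O=S(=O)(N(c1ccccc1)S(=O)(=O)C(F)(F)F)C(F)(F)F
Why: Enol triflate formation from the enolate, which can form only toward C3 because C5 is quaternary, with trapping at −78 °C that should outrun β-elimination of the silyloxy group.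

Step 19
Reactants: 35 8-bromo-9-chloro-5,5,9-trimethyl-1-methylidene-2-(triethylsilyloxy)spiro[5.5]undec-3-en-4-yl trifluoromethanesulfonate
Product: 36 [(4,8-dibromo-9-chloro-5,5,9-trimethyl-1-methylidenespiro[5.5]undec-3-en-2-yl)oxy]triethylsilane (target numbering; C6 C8 C9 as in 39; both C2 epimers)
Conditions: [Cp*Ru(MeCN)3]OTf (5 mol %), LiBr, THF, 40 °C
Reagents that add atoms: lithium bromide, [Li+].[Br-]
Why: Ruthenium-catalysed exchange of an alkenyl triflate for bromide with a lithium halide is a known triflate-to-halide conversion that uses no reducing metal, so the alkyl chloride and bromide should survive and the double bond stays in place.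

Step 20
Reactants: 36 [(4,8-dibromo-9-chloro-5,5,9-trimethyl-1-methylidenespiro[5.5]undec-3-en-2-yl)oxy]triethylsilane
Product: 38 (6S,8S,9S)-4,8-dibromo-9-chloro-5,5,9-trimethyl-1-methylidenespiro[5.5]undec-3-en-2-one, via epimeric alcohols 37 (not isolated)
Conditions: HF·pyridine, THF, 0 °C; then Dess–Martin periodinane, CH2Cl2, 0 °C
Reagents that add atoms: none
Why: Fluoride desilylation and Dess–Martin oxidation of the bis-allylic alcohol erase the uncontrolled C2 centre and give the cross-conjugated dienone, which is used at once.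

Step 21
Reactants: 38 (6S,8S,9S)-4,8-dibromo-9-chloro-5,5,9-trimethyl-1-methylidenespiro[5.5]undec-3-en-2-one
Product: 39 (2R,6S,8S,9S)-4,8-dibromo-9-chloro-5,5,9-trimethyl-1-methylidenespiro[5.5]undec-3-en-2-ol
Conditions: (S)-2-methyl-CBS-oxazaborolidine, catecholborane, toluene, −78 °C; then MeOH, aqueous work-up
Reagents that add atoms: none
Why: Corey–Bakshi–Shibata reduction: the remote stereocentres should exert little facial bias on the nearly planar dienone, so the catalyst decides, and with the fully substituted C1 side as the large group the (S)-catalyst should give the (2R)-alcohol by 1,2-reduction at low temperature.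

**Compound list**

1 | 1,4-dioxaspiro[4.5]decane-8-carboxylic acid | OC(=O)C1CCC2(CC1)OCCO2 | starting material
2 | 1-bromo-3-methylbut-2-ene | CC(C)=CCBr | starting material
3 | 3-methylbut-2-en-1-yl 1,4-dioxaspiro[4.5]decane-8-carboxylate | CC(C)=CCOC(=O)C1CCC2(CC1)OCCO2 | intermediate
4 | trimethylsilyl ketene acetal of 3 | CC(C)=CCOC(O[Si](C)(C)C)=C1CCC2(CC1)OCCO2 | intermediate
5 | trimethylsilyl 8-(2-methylbut-3-en-2-yl)-1,4-dioxaspiro[4.5]decane-8-carboxylate | C=CC(C)(C)C1(C(=O)O[Si](C)(C)C)CCC2(CC1)OCCO2 | intermediate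
6 | 8-(2-methylbut-3-en-2-yl)-1,4-dioxaspiro[4.5]decane-8-carboxylic acid | C=CC(C)(C)C1(C(=O)O)CCC2(CC1)OCCO2 | intermediate
7 | 2-(trimethylsilyl)ethanol | C[Si](C)(C)CCO | starting material
8 | 2-(trimethylsilyl)ethyl 8-(2-methylbut-3-en-2-yl)-1,4-dioxaspiro[4.5]decane-8-carboxylate | C=CC(C)(C)C1(C(=O)OCC[Si](C)(C)C)CCC2(CC1)OCCO2 | intermediate
9 | ozonide (1,2,4-trioxolane) of 8 | C1OC(OO1)C(C)(C)C2(C(=O)OCC[Si](C)(C)C)CCC3(CC2)OCCO3 | intermediate
10 | 2-(trimethylsilyl)ethyl 8-(2-methyl-1-oxopropan-2-yl)-1,4-dioxaspiro[4.5]decane-8-carboxylate | O=CC(C)(C)C1(C(=O)OCC[Si](C)(C)C)CCC2(CC1)OCCO2 | intermediate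
11 | dimethyl (1-diazo-2-oxopropyl)phosphonate | COP(=O)(OC)C(=[N+]=[N-])C(C)=O | starting material
12 | 2-(trimethylsilyl)ethyl 8-(2-methylbut-3-yn-2-yl)-1,4-dioxaspiro[4.5]decane-8-carboxylate | C#CC(C)(C)C1(C(=O)OCC[Si](C)(C)C)CCC2(CC1)OCCO2 | intermediate
13 | lithium acetylide of 12 | [Li]C#CC(C)(C)C1(C(=O)OCC[Si](C)(C)C)CCC2(CC1)OCCO2 | intermediate
14 | 2-(trimethylsilyl)ethyl 8-[2-methyl-4-(trimethylsilyl)but-3-yn-2-yl]-1,4-dioxaspiro[4.5]decane-8-carboxylate | C[Si](C)(C)C#CC(C)(C)C1(C(=O)OCC[Si](C)(C)C)CCC2(CC1)OCCO2 | intermediate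
15 | 2-(trimethylsilyl)ethyl 1-[2-methyl-4-(trimethylsilyl)but-3-yn-2-yl]-4-oxocyclohexane-1-carboxylate | C[Si](C)(C)C#CC(C)(C)C1(C(=O)OCC[Si](C)(C)C)CCC(=O)CC1 | intermediate
16 | lithium enolate of 15 (1R) | C[Si](C)(C)C#CC(C)(C)[C@@]1(C(=O)OCC[Si](C)(C)C)CCC(O[Li])=CC1 | intermediate
17 | 2-(trimethylsilyl)ethyl (1R)-1-[2-methyl-4-(trimethylsilyl)but-3-yn-2-yl]-4-(trifluoromethanesulfonyloxy)cyclohex-3-ene-1-carboxylate | C[Si](C)(C)C#CC(C)(C)[C@@]1(C(=O)OCC[Si](C)(C)C)CCC(OS(=O)(=O)C(F)(F)F)=CC1 | intermediate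
18 | 2-(trimethylsilyl)ethyl (1R)-4-methyl-1-[2-methyl-4-(trimethylsilyl)but-3-yn-2-yl]cyclohex-3-ene-1-carboxylate | C[Si](C)(C)C#CC(C)(C)[C@@]1(C(=O)OCC[Si](C)(C)C)CCC(C)=CC1 | intermediate
19 | (1R)-4-methyl-1-(2-methylbut-3-yn-2-yl)cyclohex-3-ene-1-carboxylic acid | C#CC(C)(C)[C@@]1(C(=O)O)CCC(C)=CC1 | intermediate
20 | N-bromosuccinimide | O=C1CCC(=O)N1Br | starting material
21 | bromonium carboxylate (Br on the face opposite the carboxylate) | C#CC(C)(C)[C@@]1(C(=O)[O-])CC[C@]2(C)[C@H](C1)[Br+]2 | intermediate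
22 | (1S,4R,6S)-6-bromo-1-methyl-4-(2-methylbut-3-yn-2-yl)-2-oxabicyclo[2.2.2]octan-3-one (Br anti to the lactone oxygen) | C#CC(C)(C)[C@@]1(C(=O)O2)CC[C@@]2(C)[C@@H](Br)C1 | intermediate
23 | (1R,3S,4S)-3-bromo-4-chloro-4-methyl-1-(2-methylbut-3-yn-2-yl)cyclohexane-1-carboxylic acid | C#CC(C)(C)[C@@]1(C(=O)O)CC[C@](C)(Cl)[C@@H](Br)C1 | intermediate
24 | (1R,3S,4S)-3-bromo-4-chloro-4-methyl-1-(2-methylbut-3-yn-2-yl)cyclohexane-1-carbonyl chloride | C#CC(C)(C)[C@@]1(C(=O)Cl)CC[C@](C)(Cl)[C@@H](Br)C1 | intermediate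
25 | (trimethylsilyl)methylmagnesium chloride | C[Si](C)(C)C[Mg]Cl | starting material
26 | 2-[(1R,3S,4S)-3-bromo-4-chloro-4-methyl-1-(2-methylbut-3-yn-2-yl)cyclohexyl]-1,3-bis(trimethylsilyl)propan-2-ol | C#CC(C)(C)[C@@]1(C(O)(C[Si](C)(C)C)C[Si](C)(C)C)CC[C@](C)(Cl)[C@@H](Br)C1 | intermediate
27 | {2-[(1R,3S,4S)-3-bromo-4-chloro-4-methyl-1-(2-methylbut-3-yn-2-yl)cyclohexyl]prop-2-en-1-yl}trimethylsilane | C#CC(C)(C)[C@@]1(C(=C)C[Si](C)(C)C)CC[C@](C)(Cl)[C@@H](Br)C1 | intermediate
28 | epoxide of 27 (oxirane carbon epimers) | C#CC(C)(C)[C@@]1(C2(C[Si](C)(C)C)CO2)CC[C@](C)(Cl)[C@@H](Br)C1 | intermediate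
29 | 2-[(1R,3S,4S)-3-bromo-4-chloro-4-methyl-1-(2-methylbut-3-yn-2-yl)cyclohexyl]prop-2-en-1-ol | C#CC(C)(C)[C@@]1(C(=C)CO)CC[C@](C)(Cl)[C@@H](Br)C1 | intermediate
30 | 2-[(1R,3S,4S)-3-bromo-4-chloro-4-methyl-1-(2-methylbut-3-yn-2-yl)cyclohexyl]prop-2-enal | C#CC(C)(C)[C@@]1(C(=C)C=O)CC[C@](C)(Cl)[C@@H](Br)C1 | intermediate
31 | 2-[(1S,3S,4S)-3-bromo-4-chloro-4-methyl-1-(2-methyl-3-oxobutan-2-yl)cyclohexyl]prop-2-enal | CC(=O)C(C)(C)[C@@]1(C(=C)C=O)CC[C@](C)(Cl)[C@@H](Br)C1 | intermediate
32 | lithium aldolate (C2–OLi; C4 ketone; C2 epimers) | C=C1C(O[Li])CC(=O)C(C)(C)[C@]12CC[C@](C)(Cl)[C@@H](Br)C2 | intermediate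
33 | 8-bromo-9-chloro-5,5,9-trimethyl-1-methylidene-2-(triethylsilyloxy)spiro[5.5]undecan-4-one (target numbering; C2 epimers) | C=C1C(O[Si](CC)(CC)CC)CC(=O)C(C)(C)[C@]12CC[C@](C)(Cl)[C@@H](Br)C2 | intermediate
34 | potassium enolate of 33 | C=C1C(O[Si](CC)(CC)CC)C=C(O[K])C(C)(C)[C@]12CC[C@](C)(Cl)[C@@H](Br)C2 | intermediate
35 | 8-bromo-9-chloro-5,5,9-trimethyl-1-methylidene-2-(triethylsilyloxy)spiro[5.5]undec-3-en-4-yl trifluoromethanesulfonate (target numbering; C2 epimers) | C=C1C(O[Si](CC)(CC)CC)C=C(OS(=O)(=O)C(F)(F)F)C(C)(C)[C@]12CC[C@](C)(Cl)[C@@H](Br)C2 | intermediate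
36 | [(4,8-dibromo-9-chloro-5,5,9-trimethyl-1-methylidenespiro[5.5]undec-3-en-2-yl)oxy]triethylsilane (target numbering; C2 epimers) | C=C1C(O[Si](CC)(CC)CC)C=C(Br)C(C)(C)[C@]12CC[C@](C)(Cl)[C@@H](Br)C2 | intermediate
37 | 4,8-dibromo-9-chloro-5,5,9-trimethyl-1-methylidenespiro[5.5]undec-3-en-2-ol (C2 epimers; 6S,8S,9S) | C=C1C(O)C=C(Br)C(C)(C)[C@]12CC[C@](C)(Cl)[C@@H](Br)C2 | intermediate
38 | (6S,8S,9S)-4,8-dibromo-9-chloro-5,5,9-trimethyl-1-methylidenespiro[5.5]undec-3-en-2-one | C=C1C(=O)C=C(Br)C(C)(C)[C@]12CC[C@](C)(Cl)[C@@H](Br)C2 | intermediate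
39 | (2R,6S,8S,9S)-4,8-dibromo-9-chloro-5,5,9-trimethyl-1-methylidenespiro[5.5]undec-3-en-2-ol | C=C1[C@H](O)C=C(Br)C(C)(C)[C@]12CC[C@](C)(Cl)[C@@H](Br)C2 | target

**Step count.** Total: 21 steps. Longest linear sequence: 21 steps (1 to 39; all other inputs are purchased reagents).

**Steps most likely to fail**

Step 11. What may go wrong: oxygen may close onto the secondary bromonium carbon (1,3-closure through a chair) instead of the tertiary one (1,4-closure through a boat), or trapping may be slow enough for Br+ to reach the alkyne. Fallback, setting out from 19 and rejoining at 24: if the same NBS treatment gives the regioisomeric lactone 4-bromo-4-methyl-1-(2-methylbut-3-yn-2-yl)-6-oxabicyclo[3.2.1]octan-7-one F1, it is carried on instead of 22. Its secondary C–O bond is anti-periplanar to the tertiary bromine, so the HCl and oxalyl chloride treatment of step 12 should ionise it to the same bromonium ion, and chloride should then add at the tertiary carbon while bromine shifts to C8, giving 24 by a bromine-shift relay instead of direct oxygen delivery to C9.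

Step 12. What may go wrong: chloride may enter at C8 with bromine moving to C9, the cation may lose a proton to give allylic bromides, or the lactone may re-close before the acid chloride forms. Fallback, setting out from 22 and rejoining at 30: the oxygen-for-chlorine exchange is postponed until the C1 arm is an electron-poor enal that cannot trap a cation at C9. Double addition of the organocerium reagent of step 13 to the lactone carbonyl and Peterson elimination on silica should give 2-bromo-1-methyl-4-(2-methylbut-3-yn-2-yl)-4-[3-(trimethylsilyl)prop-1-en-2-yl]cyclohexan-1-ol F2. Dimethyldioxirane and then Bu4NF should give 2-bromo-4-(3-hydroxyprop-1-en-2-yl)-1-methyl-4-(2-methylbut-3-yn-2-yl)cyclohexan-1-ol F3, and Dess–Martin oxidation of its primary allylic alcohol should give 2-[3-bromo-4-hydroxy-4-methyl-1-(2-methylbut-3-yn-2-yl)cyclohexyl]prop-2-enal F4. Thionyl chloride without base (chlorosulfite, internal return on the face of the departing oxygen, which is also the face anti to bromine) should then give 30 with retention.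

Step 8. What may go wrong: discrimination between the two enantiotopic α-methylene groups may be poor, because the axial ester sits close to the hydrogens being removed, so the enol triflate would have low enantiomeric purity. Fallback, setting out from 15 and rejoining at 19: classical resolution in place of asymmetric deprotonation. LDA and PhNTf2 should give racemic 2-(trimethylsilyl)ethyl 1-[2-methyl-4-(trimethylsilyl)but-3-yn-2-yl]-4-(trifluoromethanesulfonyloxy)cyclohex-3-ene-1-carboxylate F5. Iron-catalysed methylation should give racemic 2-(trimethylsilyl)ethyl 4-methyl-1-[2-methyl-4-(trimethylsilyl)but-3-yn-2-yl]cyclohex-3-ene-1-carboxylate F6, and Bu4NF should give racemic 4-methyl-1-(2-methylbut-3-yn-2-yl)cyclohex-3-ene-1-carboxylic acid F7. Crystallisation with 1-phenylethylamine (whichever enantiomer gives the less soluble salt of the (1R)-acid) should give 1-phenylethylammonium (1R)-4-methyl-1-(2-methylbut-3-yn-2-yl)cyclohex-3-ene-1-carboxylate F8, and acidification releases 19.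

Further compounds

F1 | step 11 | 4-bromo-4-methyl-1-(2-methylbut-3-yn-2-yl)-6-oxabicyclo[3.2.1]octan-7-one (Br anti to the lactone oxygen) | C#CC(C)(C)[C@@]1(C(=O)O2)CC[C@@](C)(Br)[C@H]2C1
F2 | step 12 | 2-bromo-1-methyl-4-(2-methylbut-3-yn-2-yl)-4-[3-(trimethylsilyl)prop-1-en-2-yl]cyclohexan-1-ol (configured as 27 with OH for Cl) | C#CC(C)(C)[C@@]1(C(=C)C[Si](C)(C)C)CC[C@](C)(O)[C@@H](Br)C1
F3 | step 12 | 2-bromo-4-(3-hydroxyprop-1-en-2-yl)-1-methyl-4-(2-methylbut-3-yn-2-yl)cyclohexan-1-ol (configured as 29 with OH for Cl) | C#CC(C)(C)[C@@]1(C(=C)CO)CC[C@](C)(O)[C@@H](Br)C1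
F4 | step 12 | 2-[3-bromo-4-hydroxy-4-methyl-1-(2-methylbut-3-yn-2-yl)cyclohexyl]prop-2-enal (configured as 30 with OH for Cl) | C#CC(C)(C)[C@@]1(C(=C)C=O)CC[C@](C)(O)[C@@H](Br)C1
F5 | step 8 | racemic 2-(trimethylsilyl)ethyl 1-[2-methyl-4-(trimethylsilyl)but-3-yn-2-yl]-4-(trifluoromethanesulfonyloxy)cyclohex-3-ene-1-carboxylate | C[Si](C)(C)C#CC(C)(C)C1(C(=O)OCC[Si](C)(C)C)CCC(OS(=O)(=O)C(F)(F)F)=CC1
F6 | step 8 | racemic 2-(trimethylsilyl)ethyl 4-methyl-1-[2-methyl-4-(trimethylsilyl)but-3-yn-2-yl]cyclohex-3-ene-1-carboxylate | C[Si](C)(C)C#CC(C)(C)C1(C(=O)OCC[Si](C)(C)C)CCC(C)=CC1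
F7 | step 8 | racemic 4-methyl-1-(2-methylbut-3-yn-2-yl)cyclohex-3-ene-1-carboxylic acid | C#CC(C)(C)C1(C(=O)O)CCC(C)=CC1
F8 | step 8 | 1-phenylethylammonium (1R)-4-methyl-1-(2-methylbut-3-yn-2-yl)cyclohex-3-ene-1-carboxylate (the structure does not show the hand of the amine) | C#CC(C)(C)[C@@]1(C(=O)[O-])CCC(C)=CC1.CC([NH3+])c1ccccc1
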